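**Long times.** Let time run and read where a flask stops: the north-west flask holds X at 42.7% after 6.00 d and 42.6% after 10.0 d, a step inside the scatter.

| flask | X | G | remark | time |
|---|---|---|---|---|
| south | 10 mM | 10.5 mM (in portions, 2) | the very flask that is asked about, followed so far; portions every 30 h |  |
| north-west | 5 mM | 10.5 mM (in portions, 2) | run made earlier; portions every 30 h |  |
| flask | 10 mM | 10.5 mM (in portions, 2) | the portions of G follow each other after 30 h, the first at the start | 15 d |

| run | time / d | X / % | L / % |
|---|---|---|---|
| south | 0.250 | 94.6 | 4.8 |
| south | 0.333 | 92.2 | 3.8 |
| south | 0.500 | 90.0 | 10.0 |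
| south | 0.833 | 85.0 | 13.2 |
| south | 1.25 | 79.9 | 15.0 |
| south | 2.08 | 62.7 | 30.3 |
| south | 3.00 | 56.8 | 38.3 |
| north-west | 0.833 | 79.1 | 15.3 |
| north-west | 1.25 | 78.5 | 18.5 |
| north-west | 2.08 | 60.5 | 36.4 |
| north-west | 3.00 | 51.0 | 42.0 |
| north-west | 5.00 | 43.8 | 47.1 |
| north-west | 6.00 | 42.7 | 49.3 |
| north-west | 10.0 | 42.6 | 50.5 |

(scatter of a reading: 1 percentage point)

- the analysis behind the earlier runs scatters by 1 percentage point, standard deviation
- steps that have been proposed: X + G <-> D; D <-> L
- the reaction counts as stopped when no species that holds the X changes by six tenths of a point or more over the second half of the time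

1. the state of affairs at 15 d: stopped, and by what, or still going (it is still moving / all of X has reacted / forward and back rates have come level / G has run out first)
2. how much of the X has reacted by 15 d
3. how much L there is at 15 d, in percent of the X charged

**Stopping constant.** At that stop the north-west flask still has 7.63 mM of G, so G has not run out. Reacted X, with D and L counted together, over the product of free X and free G reads 0.177 mM⁻¹ there: call it the stopping constant K. L reads 88.0% of that reacted X.

**Bench rule.** Hold G at its charge, the pseudo-first-order habit. The reacted fraction of X is then KG/(1 + KG), here 65.0%. But the ratio of G to X charged in the south flask is 1.05, and the rule spends 6.50 mM of the 10.5 mM of G that it holds at its charge. That is the border: a rule holding G at its charge stops working where the G it spends is no longer small beside that charge. Even at a ratio of 2.10, the north-west flask reads 57.4% reacted against the rule's 65.0%.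

**Both ends.** Keep the rule for large excess, and cap the reacted amount c by the smaller charge at the other end. One balance joins them, with X and G the charges: c = K(X − c)(G − c). For the south flask it gives 4.95 mM. My reckoning is therefore 49.5% reacted and 43.6% of L. The south flask reads 43.2% reacted at 3.00 d and the north-west flask reads level from 6.00 d, so expect the south flask level by 15 d.

**The forecast.** It says forward and back rates have come level, with 49.5% reacted and 43.5% of L: “That points to equilibrium, not reagent exhaustion.”

**The flask.** At 15 d the south flask shows this: forward and back rates have come level, 49.0% reacted, 42.0% of L.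

    X + G ⇌ D (K = 24.2 M⁻¹, k = 7.30 × 10⁻⁴ M⁻¹ s⁻¹)
    D ⇌ L (K = 6.07, k = 1.88 × 10⁻⁴ s⁻¹)

**Two returns.** Strike the return of D to X + G and conversion in the south flask climbs from 49.0% to 92.3%. Strike the return of L to D and it climbs to 90.9%, so these two returns together hold it at the stop. The dosing of G over time makes no difference to that conversion, and the balance, which has no term for dosing, lands 0.50 percentage points from the flask. Carry 0.177 mM⁻¹ to a neighbour of the south flask charged with 42 mM of G: the balance gives 85.5% reacted, and at 15 d that flask stands at 85.1%.

The numbers in the tables were generated by integration on assumed constants; noise was put on by code.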